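The target is cut across ring B: ring C is taken intact as a brominated dihydropyranone, and ring B is grown onto its enone double bond by a [4+2] benzannulation with a bis(silyloxy) ketene acetal diene that already carries the protected ring A on its terminal CH2. Because O1 sits on the enone β-carbon, which becomes C8a, the bridge-bearing diene terminus can only end up at C8, so the C6-methyl/C8-benzyl pattern of the fully substituted phloroglucinol ring B is fixed in one operation that also makes C8–C8a and C4a–C5. Debenzylation and Houben–Hoesch acylation of the last free carbon of ring A finish the synthesis.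

Key step: step 9

Remark 1: ring A keeps its aryl methyl group in the target, so the side-chain carbon enters as a new formyl group on the ring; the chain is joined by aldol addition and ionic deoxygenation because a 2,4,6-trialkoxybenzyl bromide with a free ring position is expected to self-condense before it could be alkylated.

Remark 2: compounds 6, 8 and 16 are stereoisomer mixtures whose stereo-elements are all erased later, so their SMILES carry no descriptors; diene 9 is assumed to form with 3Z geometry and its C1=C2 geometry is irrelevant.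

Step 1
Reactants: 1 2-methylphloroglucinol (2-methylbenzene-1,3,5-triol)
Product: 3 2,4,6-trihydroxy-3-methylbenzaldehyde, via iminium chloride 2 (not isolated)
Conditions: POCl3, DMF, EtOAc, 0 °C → rt; then H2O, 60 °C
Reagents that add atoms: N,N-dimethylformamide CN(C)C=O; water O
Why: Vilsmeier–Haack formylation: the chloroiminium ion from DMF and POCl3 should attack one of the two equivalent free positions of the electron-rich triol, the iminium salt 2 deactivates the ring against a second attack, and water hydrolyses it to the aldehyde.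

Step 2
Reactants: 3 2,4,6-trihydroxy-3-methylbenzaldehyde
Product: 4 2,4,6-tris(benzyloxy)-3-methylbenzaldehyde
Conditions: BnBr (3.6 equiv), K2CO3, DMF, 60 °C
Reagents that add atoms: benzyl bromide BrCc1ccccc1
Why: Williamson etherification: with K2CO3 in DMF the formyl-deactivated phloroglucinol should alkylate on oxygen and not on carbon, the excess halide and gentle heating serving the two hydroxyls that are hydrogen-bonded to the aldehyde.

Step 3
Reactants: 4 2,4,6-tris(benzyloxy)-3-methylbenzaldehyde; 5 methyl 2-methyl-3-oxobutanoate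
Product: 6 methyl 5-hydroxy-2-methyl-3-oxo-5-[2,4,6-tris(benzyloxy)-3-methylphenyl]pentanoate (racemic mixture of diastereomers)
Conditions: 5, LiN(iPr)2 (2.2 equiv), THF, 0 °C; then 4, −78 °C; AcOH, −78 °C
Reagents that add atoms: none
Why: Aldol addition of the dianion of a β-keto ester, which reacts at its terminal γ-carbon, to a non-enolisable aldehyde; the new carbinol centre (C5) forms without control and is removed in step 4, and the epimerisable C2 centre disappears in step 5.

Step 4
Reactants: 6 methyl 5-hydroxy-2-methyl-3-oxo-5-[2,4,6-tris(benzyloxy)-3-methylphenyl]pentanoate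
Product: 7 methyl 2-methyl-3-oxo-5-[2,4,6-tris(benzyloxy)-3-methylphenyl]pentanoate (racemic)
Conditions: Et3SiH, TFA, CH2Cl2, 0 °C
Reagents that add atoms: none
Why: Ionic hydrogenation: acid ionises the benzylic alcohol to a cation stabilised by three alkoxy groups and triethylsilane delivers hydride to it, while the keto ester and the benzyl ethers should not react at 0 °C.

Step 5
Reactants: 7 methyl 2-methyl-3-oxo-5-[2,4,6-tris(benzyloxy)-3-methylphenyl]pentanoate
Product: 8 methyl 2-methyl-5-[2,4,6-tris(benzyloxy)-3-methylphenyl]-3-(trimethylsilyloxy)pent-2-enoate (E/Z mixture, used crude)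
Conditions: TMSCl, Et3N, toluene, rt
Reagents that add atoms: chlorotrimethylsilane C[Si](C)(C)Cl
Why: O-Silylation of the β-keto ester enol, the standard first stage in making 1,3-bis(silyloxy) dienes; the geometry of the new double bond is of no consequence because it becomes the C2–C3 single bond of the diene.

Step 6
Reactants: 8 methyl 2-methyl-5-[2,4,6-tris(benzyloxy)-3-methylphenyl]-3-(trimethylsilyloxy)pent-2-enoate
Product: 9 (3Z)-1-methoxy-2-methyl-1,3-bis(trimethylsilyloxy)-5-[2,4,6-tris(benzyloxy)-3-methylphenyl]penta-1,3-diene (used crude)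
Conditions: LiN(iPr)2, THF, −78 °C; TMSCl, −78 °C → rt
Reagents that add atoms: chlorotrimethylsilane C[Si](C)(C)Cl
Why: Vinylogous (γ) deprotonation of the silyloxy enoate by the lithium amide and O-silylation of the extended enolate give the 1-methoxy-1,3-bis(silyloxy) diene, kinetic deprotonation being expected to place the C4 substituent cis to the C3 silyloxy group (3Z).

Step 7
Reactants: 10 (E)-4-methoxybut-3-en-2-one; 11 acetone
Product: 13 2,2-dimethyl-2,3-dihydro-4H-pyran-4-one, via hydroxy enone 12 (not isolated)
Conditions: 10, LiN(iPr)2, THF, −78 °C; acetone, −78 °C; then 2 M HCl, 0 °C → rt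
Reagents that add atoms: none
Why: Aldol addition of the kinetic lithium enolate of the vinylogous ester to acetone, then acid-catalysed 6-endo-trig oxa-Michael addition of the tertiary hydroxyl to the β-methoxy enone and loss of methanol, a standard entry to 2,3-dihydro-4H-pyran-4-ones.

Step 8
Reactants: 13 2,2-dimethyl-2,3-dihydro-4H-pyran-4-one
Product: 15 5-bromo-2,2-dimethyl-2,3-dihydro-4H-pyran-4-one, via trans-dibromide 14 (not isolated)
Conditions: Br2, CH2Cl2, 0 °C; then Et3N, 0 °C → rt
Reagents that add atoms: bromine BrBr
Why: α-Bromination of an enone by addition–elimination: bromine adds anti across the enol ether double bond to give the racemic trans dibromide, and Et3N removes the acidic C5 proton with loss of the anomeric bromide, so both transient stereocentres vanish.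

Step 9
Reactants: 9 (3Z)-1-methoxy-2-methyl-1,3-bis(trimethylsilyloxy)-5-[2,4,6-tris(benzyloxy)-3-methylphenyl]penta-1,3-diene; 15 5-bromo-2,2-dimethyl-2,3-dihydro-4H-pyran-4-one
Product: 18 5,7-dihydroxy-2,2,6-trimethyl-8-{[2,4,6-tris(benzyloxy)-3-methylphenyl]methyl}chroman-4-one, via bromo ketal cycloadduct 16 (not isolated), via silyl ether 17 (not isolated)
Conditions: 9 (1.5 equiv), toluene, 80 °C; then DBU, 0 °C → rt; then 1 M HCl, THF, rt
Reagents that add atoms: none
Why: The electron-rich diene 9 should add to the bromo enone 15 in a strongly asynchronous [4+2] cycloaddition, C4 of the diene bonding to the oxygen-bearing β-carbon (C8–C8a) and the ketene acetal carbon to the brominated α-carbon (C4a–C5) to give the cis-fused adduct 16; collapse of the methyl silyl ketal at C5 (loss of MeOSiMe3), DBU-mediated dehydrobromination across C4a–C8a and tautomerisation of the C8–H dienone then give arene 17, and dilute acid removes the remaining silyl group. The closest known reaction type is the Diels–Alder benzannulation of 1-alkoxy-1,3-bis(silyloxy)dienes with α-halo enones and haloquinones, which aromatises by loss of hydrogen halide. Ring B is closed as a six-membered carbocycle by the intermolecular cycloaddition itself; should the reaction run stepwise, the second bond forms by 6-exo-trig attack of the C4a enol carbon on the ester-level carbon C5 after a Mukaiyama–Michael addition. The four stereocentres of 16 (C4a, C5, C8, C8a) are all destroyed on aromatisation, so none needs control. The step needs regioselectivity, which polarisation should secure: the C3 silyloxy group makes C4 of the diene its nucleophilic terminus and the ring C carbonyl makes the oxygen-bearing β-carbon of 15 its electrophilic terminus, so the benzyl-bearing carbon must become C8 next to O1. It also needs loss of HBr in preference to expulsion of O1, which the quaternary C4a of 16 (no enolisation of the ring C ketone toward C8a) and the absence of Lewis acid should favour.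

Step 10
Reactants: 18 5,7-dihydroxy-2,2,6-trimethyl-8-{[2,4,6-tris(benzyloxy)-3-methylphenyl]methyl}chroman-4-one
Product: 19 5,7-dihydroxy-2,2,6-trimethyl-8-[(2,4,6-trihydroxy-3-methylphenyl)methyl]chroman-4-one
Conditions: H2 (1 atm), Pd/C, EtOAc–MeOH, rt
Reagents that add atoms: none
Why: Hydrogenolysis of the three aryl benzyl ethers over Pd/C; the hydrogen-bonded aryl ketone of ring C and the diarylmethane bridge should not be reduced at room temperature and atmospheric pressure.

Step 11
Reactants: 19 5,7-dihydroxy-2,2,6-trimethyl-8-[(2,4,6-trihydroxy-3-methylphenyl)methyl]chroman-4-one; 20 isobutyronitrile (2-methylpropanenitrile)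
Product: 22 5,7-dihydroxy-2,2,6-trimethyl-8-{[2,4,6-trihydroxy-3-methyl-5-(2-methylpropanoyl)phenyl]methyl}chroman-4-one, via ketiminium chloride 21 (not isolated)
Conditions: 20, ZnCl2, HCl (g), Et2O, 0 °C → rt; then H2O, 90 °C
Reagents that add atoms: water O
Why: Houben–Hoesch acylation: the nitrilium species from the nitrile, HCl and ZnCl2 should attack the only unsubstituted aromatic carbon of 19, which lies between two hydroxyls of ring A, and hot water hydrolyses the ketiminium salt 21 to the aryl ketone.

Compound list
1 | 2-methylbenzene-1,3,5-triol (2-methylphloroglucinol) | Cc1c(O)cc(O)cc1O | starting material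
2 | N-[(2,4,6-trihydroxy-3-methylphenyl)methylidene]-N-methylmethanaminium chloride | C[N+](C)=Cc1c(O)cc(O)c(C)c1O.[Cl-] | intermediate (not isolated)
3 | 2,4,6-trihydroxy-3-methylbenzaldehyde | O=Cc1c(O)cc(O)c(C)c1O | intermediate
4 | 2,4,6-tris(benzyloxy)-3-methylbenzaldehyde | O=Cc1c(OCc2ccccc2)cc(OCc2ccccc2)c(C)c1OCc1ccccc1 | intermediate
5 | methyl 2-methyl-3-oxobutanoate (racemic) | COC(=O)C(C)C(C)=O | starting material
6 | methyl 5-hydroxy-2-methyl-3-oxo-5-[2,4,6-tris(benzyloxy)-3-methylphenyl]pentanoate (racemic mixture of diastereomers) | COC(=O)C(C)C(=O)CC(O)c1c(OCc2ccccc2)cc(OCc2ccccc2)c(C)c1OCc1ccccc1 | intermediate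
7 | methyl 2-methyl-3-oxo-5-[2,4,6-tris(benzyloxy)-3-methylphenyl]pentanoate (racemic) | COC(=O)C(C)C(=O)CCc1c(OCc2ccccc2)cc(OCc2ccccc2)c(C)c1OCc1ccccc1 | intermediate
8 | methyl 2-methyl-5-[2,4,6-tris(benzyloxy)-3-methylphenyl]-3-(trimethylsilyloxy)pent-2-enoate (E/Z mixture) | COC(=O)C(C)=C(O[Si](C)(C)C)CCc1c(OCc2ccccc2)cc(OCc2ccccc2)c(C)c1OCc1ccccc1 | intermediate
9 | (3Z)-1-methoxy-2-methyl-1,3-bis(trimethylsilyloxy)-5-[2,4,6-tris(benzyloxy)-3-methylphenyl]penta-1,3-diene (C1=C2 geometry undefined) | COC(O[Si](C)(C)C)=C(C)/C(O[Si](C)(C)C)=C/Cc1c(OCc2ccccc2)cc(OCc2ccccc2)c(C)c1OCc1ccccc1 | intermediate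
10 | (E)-4-methoxybut-3-en-2-one | CO/C=C/C(C)=O | starting material
11 | acetone | CC(C)=O | starting material
12 | (E)-5-hydroxy-1-methoxy-5-methylhex-1-en-3-one | CO/C=C/C(=O)CC(C)(C)O | intermediate (not isolated)
13 | 2,2-dimethyl-2,3-dihydro-4H-pyran-4-one | CC1(C)CC(=O)C=CO1 | intermediate
14 | trans-5,6-dibromo-2,2-dimethyloxan-4-one (racemic; one enantiomer drawn) | CC1(C)CC(=O)[C@H](Br)[C@@H](Br)O1 | intermediate (not isolated)
15 | 5-bromo-2,2-dimethyl-2,3-dihydro-4H-pyran-4-one | CC1(C)CC(=O)C(Br)=CO1 | intermediate
16 | 4a-bromo-5-methoxy-2,2,6-trimethyl-8-{[2,4,6-tris(benzyloxy)-3-methylphenyl]methyl}-5,7-bis(trimethylsilyloxy)-2,3,4a,5,8,8a-hexahydro-4H-chromen-4-one (cis-fused, mixture of diastereomers) | COC1(O[Si](C)(C)C)C(C)=C(O[Si](C)(C)C)C(Cc2c(OCc3ccccc3)cc(OCc3ccccc3)c(C)c2OCc2ccccc2)C2OC(C)(C)CC(=O)C12Br | intermediate (not isolated)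
17 | 5-hydroxy-2,2,6-trimethyl-8-{[2,4,6-tris(benzyloxy)-3-methylphenyl]methyl}-7-(trimethylsilyloxy)chroman-4-one | Cc1c(O[Si](C)(C)C)c(Cc2c(OCc3ccccc3)cc(OCc3ccccc3)c(C)c2OCc2ccccc2)c2OC(C)(C)CC(=O)c2c1O | intermediate (not isolated)
18 | 5,7-dihydroxy-2,2,6-trimethyl-8-{[2,4,6-tris(benzyloxy)-3-methylphenyl]methyl}chroman-4-one | Cc1c(O)c(Cc2c(OCc3ccccc3)cc(OCc3ccccc3)c(C)c2OCc2ccccc2)c2OC(C)(C)CC(=O)c2c1O | intermediate
19 | 5,7-dihydroxy-2,2,6-trimethyl-8-[(2,4,6-trihydroxy-3-methylphenyl)methyl]chroman-4-one | Cc1c(O)c(Cc2c(O)cc(O)c(C)c2O)c2OC(C)(C)CC(=O)c2c1O | intermediate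
20 | 2-methylpropanenitrile (isobutyronitrile) | CC(C)C#N | starting material
21 | 1-{3-[(5,7-dihydroxy-2,2,6-trimethyl-4-oxochroman-8-yl)methyl]-2,4,6-trihydroxy-5-methylphenyl}-2-methylpropan-1-iminium chloride | CC(C)C(=[NH2+])c1c(O)c(C)c(O)c(Cc2c(O)c(C)c(O)c3c2OC(C)(C)CC3=O)c1O.[Cl-] | intermediate (not isolated)
22 | 5,7-dihydroxy-2,2,6-trimethyl-8-{[2,4,6-trihydroxy-3-methyl-5-(2-methylpropanoyl)phenyl]methyl}chroman-4-one (CNP0186856.0) | Cc1c(O)c(Cc2c(O)c(C)c(O)c3c2OC(C)(C)CC3=O)c(O)c(C(=O)C(C)C)c1O | target

Total step count: 11.
Longest linear sequence: 9 steps (steps 1–6, then 9, 10 and 11, from 1 to 22); the dienophile branch (steps 7 and 8) joins at step 9.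

Steps most likely to fail

1. Step 9. Donation from the ring oxygen lowers the electrophilicity of the enone, so the cycloaddition may be slower than thermal silyl migration and hydrolysis of the diene. Bromine may also be transferred from the α-bromo ketone to the ketene acetal, or ring C may open by expulsion of O1 during the base stage in place of dehydrobromination. The fallback sets out from 1 and comes back to the route at 19. Friedel–Crafts acylation of 1 with 3-methylbut-2-enoic acid in MeSO3H/P2O5, with oxa-Michael closure in the same flask, should give 5,7-dihydroxy-2,2,6-trimethylchroman-4-one F1, to be separated from its 8-methyl isomer. Mannich aminomethylation of its only free ring carbon (C8) with dimethylmethylideneammonium iodide should give 8-[(dimethylamino)methyl]-5,7-dihydroxy-2,2,6-trimethylchroman-4-one F2. Heating F2 with an excess of 1 in dioxane should expel dimethylamine, and the ortho-quinone methide so formed should alkylate a free position of 1 to give 19, which continues with step 11.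

2. Step 11. Under HCl/ZnCl2 and during the hot aqueous hydrolysis, protonation at the bridge-bearing carbons of the electron-rich pentaphenol may lead to scission or scrambling of the methylene bridge, and attack at the crowded last ring position may be slow. The fallback sets out from 18 and comes back at 22, with the acylation moved before the debenzylation. Friedel–Crafts acylation of the trialkoxyarene ring A of 18 with the mixed anhydride from 2-methylpropanoic acid and trifluoroacetic anhydride (CH2Cl2, 0 °C, no Lewis acid) should give 5,7-dihydroxy-2,2,6-trimethyl-8-{[2,4,6-tris(benzyloxy)-3-methyl-5-(2-methylpropanoyl)phenyl]methyl}chroman-4-one F3; a short K2CO3/MeOH treatment cleaves any ester formed at O7. Hydrogenolysis of F3 over Pd/C should then give 22 directly.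

3. Step 4. Capture of the benzylic cation by the free ring position of a second molecule may compete with hydride transfer, and acid may remove benzyl ethers or lactonise the hydroxy keto ester. The fallback sets out from 4 and comes back at 7. Horner–Wadsworth–Emmons olefination of 4 with trimethyl phosphonoacetate (NaH, THF) should give methyl (E)-3-[2,4,6-tris(benzyloxy)-3-methylphenyl]prop-2-enoate F4. Conjugate reduction with Mg in MeOH should give methyl 3-[2,4,6-tris(benzyloxy)-3-methylphenyl]propanoate F5. Crossed Claisen condensation of F5 with an excess of the lithium enolate of methyl propanoate (LiN(iPr)2, THF, −78 °C → 0 °C) should give 7.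

Further compounds
F1 | step 9 | 5,7-dihydroxy-2,2,6-trimethylchroman-4-one | Cc1c(O)cc2OC(C)(C)CC(=O)c2c1O
F2 | step 9 | 8-[(dimethylamino)methyl]-5,7-dihydroxy-2,2,6-trimethylchroman-4-one | Cc1c(O)c(CN(C)C)c2OC(C)(C)CC(=O)c2c1O
F3 | step 11 | 5,7-dihydroxy-2,2,6-trimethyl-8-{[2,4,6-tris(benzyloxy)-3-methyl-5-(2-methylpropanoyl)phenyl]methyl}chroman-4-one | Cc1c(O)c(Cc2c(OCc3ccccc3)c(C(=O)C(C)C)c(OCc3ccccc3)c(C)c2OCc2ccccc2)c2OC(C)(C)CC(=O)c2c1O
F4 | step 4 | methyl (E)-3-[2,4,6-tris(benzyloxy)-3-methylphenyl]prop-2-enoate | COC(=O)/C=C/c1c(OCc2ccccc2)cc(OCc2ccccc2)c(C)c1OCc1ccccc1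
F5 | step 4 | methyl 3-[2,4,6-tris(benzyloxy)-3-methylphenyl]propanoate | COC(=O)CCc1c(OCc2ccccc2)cc(OCc2ccccc2)c(C)c1OCc1ccccc1
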